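**Assumption:** the target SMILES has no stereocentre, no stereogenic alkene and a symmetric 2,6-diprenyl aryl ring (no atropisomerism), so the molecule is achiral and no stereocontrol is needed.

## Retrosynthetic overview

1. Last step is a simple O–Si cleavage to free the 6-OH.
2. Key disconnection is the aryl–C2(benzofuran) bond: Negishi coupling of a 2-benzofuranylzinc with a hindered aryl chloride.
3. The aryl chloride comes from 1-chloro-3,5-dimethoxybenzene by 2,6-dibromination, then double linear-selective prenyl Negishi coupling at C–Br (C–Cl kept as the handle).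
4. The benzofuranylzinc comes from commercial benzofuran-6-ol by O-silylation and C2 lithiation/zincation.
5. No ring is constructed: both the benzene and the benzofuran are bought intact.

## Route

**Step 1**
Reactants: **1** 1-chloro-3,5-dimethoxybenzene; **2** N-bromosuccinimide
Product: **3** 2,4-dibromo-3-chloro-1,5-dimethoxybenzene (Cl flanked by two Br; the CH between the two OMe groups untouched)
Conditions: NBS (2.1 equiv), MeCN, 0 °C → rt (warm to 40 °C to finish the second bromination)
Reagents that add atoms: NBS, O=C1CCC(=O)N1Br (2 × Br)
Why: electrophilic aromatic bromination; each OMe directs para more strongly than ortho, so both Br enter next to Cl rather than between the two OMe groups, as seen for other 5-substituted 1,3-dimethoxybenzenes.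

**Step 2**
Reactants: **3**; **4** prenyl bromide (1-bromo-3-methylbut-2-ene), converted in the same operation to prenylzinc bromide (not isolated, not counted as a step)
Product: **5** 3-chloro-1,5-dimethoxy-2,4-bis(3-methylbut-2-en-1-yl)benzene
Conditions: prenylZnBr (2.6 equiv; from **4**, Zn dust, LiCl, THF, 0 °C → rt), CPhos Pd G3 (4 mol %), THF, rt
Reagents that add atoms: prenylzinc bromide, CC(C)=CC[Zn]Br, made from prenyl bromide, CC(C)=CCBr (2 × C5H9)
Why: linear(α)-selective allyl Negishi coupling; the bulky biarylphosphine favours reductive elimination from the primary σ-prenyl Pd species, and C–Br undergoes oxidative addition far faster than the doubly flanked C–Cl at rt.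

**Step 3**
Reactants: **6** benzofuran-6-ol; **7** triisopropylsilyl chloride
Product: **8** (benzofuran-6-yloxy)triisopropylsilane
Conditions: TIPSCl, imidazole, DMF, rt
Reagents that add atoms: TIPSCl, CC(C)[Si](Cl)(C(C)C)C(C)C
Why: standard phenol silylation; TIPS tolerates n-BuLi and is removed by fluoride without touching the aryl methyl ethers or prenyl alkenes.

**Step 4**
Reactants: **8** (1.5 equiv); **5** (1.0 equiv)
Product: **9** {[2-(3,5-dimethoxy-2,6-bis(3-methylbut-2-en-1-yl)phenyl)benzofuran-6-yl]oxy}triisopropylsilane
Conditions: **8**, n-BuLi, THF, −78 °C; ZnCl2, −78 °C → rt; then **5**, XPhos Pd G3 (4 mol %), THF, 65 °C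
Reagents that add atoms: none (Li, Zn and Cl are lost)
Why: benzofuran lithiates cleanly at C2 (α to O); after transmetalation to zinc, a Negishi coupling with the di-ortho-substituted aryl chloride is feasible with a bulky dialkylbiarylphosphine Pd catalyst because the five-membered heteroaryl partner is sterically small.

**Step 5**
Reactants: **9**
Product: **10** lakoochin A, 2-[3,5-dimethoxy-2,6-bis(3-methylbut-2-en-1-yl)phenyl]benzofuran-6-ol
Conditions: TBAF, THF, 0 °C → rt; aq. NH4Cl work-up
Reagents that add atoms: none
Why: fluoride-mediated desilylation of the aryl silyl ether; methyl ethers, prenyl groups and the benzofuran are inert.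

## Compound list

1 | 1-chloro-3,5-dimethoxybenzene | COc1cc(Cl)cc(OC)c1 | starting material
2 | N-bromosuccinimide | O=C1CCC(=O)N1Br | starting material (reagent)
3 | 2,4-dibromo-3-chloro-1,5-dimethoxybenzene | COc1cc(OC)c(Br)c(Cl)c1Br | intermediate
4 | prenyl bromide (1-bromo-3-methylbut-2-ene) | CC(C)=CCBr | starting material
5 | 3-chloro-1,5-dimethoxy-2,4-bis(3-methylbut-2-en-1-yl)benzene | COc1cc(OC)c(CC=C(C)C)c(Cl)c1CC=C(C)C | intermediate
6 | benzofuran-6-ol | Oc1ccc2ccoc2c1 | starting material
7 | triisopropylsilyl chloride | CC(C)[Si](Cl)(C(C)C)C(C)C | starting material (reagent)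
8 | (benzofuran-6-yloxy)triisopropylsilane | CC(C)[Si](Oc1ccc2ccoc2c1)(C(C)C)C(C)C | intermediate
9 | TIPS-protected lakoochin A | COc1cc(OC)c(CC=C(C)C)c(-c2cc3ccc(O[Si](C(C)C)(C(C)C)C(C)C)cc3o2)c1CC=C(C)C | intermediate
10 | lakoochin A | COc1cc(OC)c(CC=C(C)C)c(-c2cc3ccc(O)cc3o2)c1CC=C(C)C | target

## Summary

**Total steps:** 5 (in-situ formation of prenylzinc bromide not counted).
**Longest linear sequence:** 4 steps (1 → 3 → 5 → 9 → 10); the benzofuran branch is 3 steps (6 → 8 → 9 → 10).

**Steps most likely to fail, with fallbacks**

1. **Step 4, hindered Negishi at a di-ortho-prenyl aryl chloride.** Fallback: build the furan ring instead of coupling to it. Make 2,6-diprenyl-3,5-dimethoxyphenylacetylene (from 3,5-dimethoxybenzaldehyde by 2,6-dibromination, acetal protection, prenylation, deprotection and Ohira–Bestmann homologation). Then Sonogashira-couple it with 4-iodoresorcinol diacetate and close the ring by base-mediated deacetylation and 5-endo-dig cyclisation.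

2. **Step 2, double prenylation.** Risks are branched (reverse-prenyl) isomers, stalling at the mono-coupled stage, or attack at C–Cl. Fallback: couple plain allyl groups (allylSnBu3 Stille or allylBpin Suzuki, where no α/γ issue exists), then convert allyl to prenyl by cross-metathesis with 2-methyl-2-butene (Grubbs II).

3. **Step 1, regiochemistry of dibromination.** The risk is bromination at the position between the two OMe groups. Fallback: use an anilide to control the pattern. 2,6-Dibrominate N-(3,5-dimethoxyphenyl)acetamide, deacetylate, and install the chlorine last by Sandmeyer chlorination (t-BuONO, CuCl2, MeCN), arriving at the same intermediate **3**.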